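**Plan**
1. Cuts: after removal of twenty benzyl ethers, both aryl bonds of C4 of the top unit are cut (C4–C4a inside its pyran ring, and C4–C8 to ring A of the middle unit). This gives a benzylated epigallocatechin gallate-(4β→8)-epigallocatechin dimer and an open-chain (2S,3R)-2-benzyloxy-3-aryloxy-3-arylpropanal. The dimer is cut at C4(middle)–C8(bottom); the aldehyde at its aryl ether bond O1–C8a and at C2–C3 (aldol).
2. Enabling feature: C4 of the top unit lies between two phloroglucinol-type rings. It can therefore enter as an aldehyde carbon that is arylated twice: first by the carbon ortho to O1 of its own 3,5-dioxygenated ring A (six-membered closure O1–C2–C3–C4–C4a–C8a), then, as the ring-A-stabilised quinone-methide-type C4 cation, by C8 of the middle unit.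
3. Forward order: the pyran rings of the bottom and middle units come intact from (−)-epigallocatechin and are joined 4β→8. The top unit is carried as an open chain; its pyran ring closes last, in the flask in which it is linked to the dimer. Global hydrogenolysis ends the route.
4. Stereochemistry: bottom and middle units (2R,3R) come from the chiral pool. Top C2/C3 come from an Evans syn glycolate aldol followed by O-arylation with retention. Both interflavan C4 centres are set by attack trans to the axial C3 oxygen substituent (4β).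

Key step: step 13

Remark: the SMILES is read as epigallocatechin-(4β→8)-epigallocatechin 3-O-gallate-(4β→8)-epigallocatechin, every unit 2R,3R (2,3-cis) and both interflavan bonds 4β (3,4-trans); the acid of step 13 is taken to turn over, water being its only co-product.

**Step 1**
Reactants: 1 (−)-epigallocatechin
Product: 2 5,7,3',4',5'-penta-O-benzyl-(−)-epigallocatechin (3-OH free)
Conditions: BnBr (5.5 equiv), K2CO3, degassed DMF, 0 °C → rt, Ar
Reagents that add atoms: benzyl bromide, BrCc1ccccc1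
Why: Williamson etherification in which carbonate deprotonates only the five phenols, so the secondary 3-OH should stay free and no stereocentre is touched.

**Step 2**
Reactants: 2 5,7,3',4',5'-penta-O-benzyl-(−)-epigallocatechin
Product: 3 3,5,7,3',4',5'-hexa-O-benzyl-(−)-epigallocatechin
Conditions: NaH, BnBr, DMF, 0 °C → rt
Reagents that add atoms: benzyl bromide, BrCc1ccccc1
Why: Williamson etherification of the secondary alkoxide; with all phenols capped the base cannot open the pyran ring, so C2 and C3 are not affected.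

**Step 3**
Reactants: 2 5,7,3',4',5'-penta-O-benzyl-(−)-epigallocatechin
Product: 4 4β-(2-ethoxyethoxy)-5,7,3',4',5'-penta-O-benzyl-epigallocatechin (3-OH free, 3,4-trans)
Conditions: DDQ (2 equiv), 2-ethoxyethanol, CH2Cl2, rt
Reagents that add atoms: 2-ethoxyethanol, CCOCCO
Why: DDQ benzylic oxidation at C4 (hydride abstraction assisted by the three ring-A oxygens) with SN1-type trapping by the alcohol trans to the axial 3-OH, the standard C4 activation of benzylated flavan-3-ols.

**Step 4**
Reactants: 4 4β-(2-ethoxyethoxy)-penta-O-benzyl-epigallocatechin; 5 3,4,5-tris(benzyloxy)benzoic acid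
Product: 6 4β-(2-ethoxyethoxy)-5,7,3',4',5'-penta-O-benzyl-epigallocatechin 3-O-[3,4,5-tris(benzyloxy)benzoate]
Conditions: DCC, DMAP (cat.), CH2Cl2, rt
Reagents that add atoms: none
Why: Steglich esterification of the only free hydroxyl under neutral conditions that leave the acid-labile C4 ether intact.

**Step 5**
Reactants: 6 galloylated C4-activated middle unit; 3 hexa-O-benzyl-epigallocatechin (3 equiv, excess recovered)
Product: 7 [5,7,3',4',5'-penta-O-benzyl-epigallocatechin 3-O-(3,4,5-tri-O-benzylgallate)]-(4β→8)-3,5,7,3',4',5'-hexa-O-benzyl-epigallocatechin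
Conditions: TMSOTf (cat.), CH2Cl2, −78 °C; Et3N
Reagents that add atoms: none
Why: Lewis-acid-mediated Friedel–Crafts interflavan coupling in which C8 of 3 attacks the ionised C4 from the β face, trans to the axial 3-acyloxy group (4β→8), while the excess of 3 should suppress chain growth through the free C8 of 6.

**Step 6**
Reactants: 8 (S)-4-benzyloxazolidin-2-one; 9 benzyloxyacetyl chloride
Product: 10 (S)-4-benzyl-3-[(benzyloxy)acetyl]oxazolidin-2-one
Conditions: Et3N, DMAP (cat.), CH2Cl2, 0 °C → rt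
Reagents that add atoms: none
Why: N-acylation of the oxazolidinone with an acid chloride, the usual entry to Evans imides.

**Step 7**
Reactants: 10 (S)-4-benzyl-3-[(benzyloxy)acetyl]oxazolidin-2-one; 11 3,4,5-tris(benzyloxy)benzaldehyde
Product: 13 (S)-4-benzyl-3-[(2S,3R)-2-(benzyloxy)-3-hydroxy-3-[3,4,5-tris(benzyloxy)phenyl]propanoyl]oxazolidin-2-one, via Z boron enolate 12 (not isolated)
Conditions: Bu2BOTf, Et3N, CH2Cl2, −78 → 0 °C; 11, −78 → 0 °C; pH 7 buffer/MeOH
Reagents that add atoms: none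
Why: Evans syn aldol in which the Z boron enolate reacts through a Zimmerman–Traxler chair whose face is fixed by the benzyl group of the auxiliary, which should give the (2S,3R) syn adduct, that is the future C3 and C2 of the top unit.

**Step 8**
Reactants: 13 syn aldol adduct
Product: 14 (1R,2R)-2-(benzyloxy)-1-[3,4,5-tris(benzyloxy)phenyl]propane-1,3-diol
Conditions: LiBH4, MeOH (1 equiv), THF, 0 °C
Reagents that add atoms: none
Why: Reductive cleavage of the imide by borohydride releases the primary alcohol and the auxiliary without enolising either stereocentre.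

**Step 9**
Reactants: 14 (1R,2R)-diol
Product: 15 (1R,2R)-2-(benzyloxy)-3-[(tert-butyldiphenylsilyl)oxy]-1-[3,4,5-tris(benzyloxy)phenyl]propan-1-ol
Conditions: TBDPSCl, imidazole, CH2Cl2, 0 °C
Reagents that add atoms: tert-butyl(chloro)diphenylsilane, CC(C)(C)[Si](Cl)(c1ccccc1)c1ccccc1
Why: Selective silylation of the primary over the hindered secondary benzylic hydroxyl; the diphenylsilyl group is chosen because it resists 1,3-migration under the basic conditions of the next step.

**Step 10**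
Reactants: 15 silyl-protected benzylic alcohol; 16 1,3-bis(benzyloxy)-5-bromobenzene
Product: 17 tert-butyl{(2R,3R)-2-(benzyloxy)-3-[3,5-bis(benzyloxy)phenoxy]-3-[3,4,5-tris(benzyloxy)phenyl]propoxy}diphenylsilane
Conditions: [Pd(allyl)Cl]2 (2.5 mol%), RockPhos (7.5 mol%), Cs2CO3, toluene, 90 °C
Reagents that add atoms: none
Why: Palladium-catalysed C–O cross-coupling (Buchwald–Hartwig etherification) of a secondary alcohol with an aryl bromide, in which the C–O bond at the carbinol carbon is never broken, so the configuration of the future C2 is retained.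

**Step 11**
Reactants: 17 silyl-protected aryl ether
Product: 18 (2R,3R)-2-(benzyloxy)-3-[3,5-bis(benzyloxy)phenoxy]-3-[3,4,5-tris(benzyloxy)phenyl]propan-1-ol
Conditions: HF·pyridine, THF, 0 °C → rt
Reagents that add atoms: none
Why: Fluoride desilylation of the primary silyl ether; aryl and benzyl ethers are inert.

**Step 12**
Reactants: 18 primary alcohol
Product: 19 (2S,3R)-2-(benzyloxy)-3-[3,5-bis(benzyloxy)phenoxy]-3-[3,4,5-tris(benzyloxy)phenyl]propanal
Conditions: Dess–Martin periodinane, CH2Cl2, 0 °C → rt; used crude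
Reagents that add atoms: none
Why: Dess–Martin oxidation under non-basic conditions should avoid enolisation of the α-alkoxy aldehyde and loss of the β-aryloxy group, and the aldehyde is used without chromatography.

**Step 13**
Reactants: 19 (2S,3R)-aldehyde (added slowly); 7 protected dimer (1.5 equiv, excess recovered)
Product: 22 3,5,7,3',4',5'-hexa-O-benzyl-epigallocatechin-(4β→8)-[5,7,3',4',5'-penta-O-benzyl-epigallocatechin 3-O-(3,4,5-tri-O-benzylgallate)]-(4β→8)-3,5,7,3',4',5'-hexa-O-benzyl-epigallocatechin, via ring-closed flavan-4-ol 20 (not isolated), via flavan-4-yl cation 21 (not isolated)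
Conditions: TMSOTf (0.3 equiv), 4 Å MS, CH2Cl2, −78 → −40 °C; Et3N
Reagents that add atoms: none
Why: Proposed new method: the acid activates the aldehyde of 19 as an oxocarbenium ion that is attacked by the ring carbon ortho to the aryl ether oxygen (flanked by O1 and one benzyloxy group, para to the other) in a 6-exo-trig Friedel–Crafts hydroxyalkylation, forming C4–C4a and closing the pyran ring (20); ionisation of the C4–OH then gives cation 21, an O-alkylated quinone methide of ring A, which C8 of the galloylated upper unit of 7 captures. The closest known reaction types are the acid-mediated twofold arylation of aldehydes by electron-rich arenes (Baeyer condensation) and the Lewis-acid coupling of 4-hydroxy- or 4-alkoxyflavans with flavan nucleophiles used for procyanidins; new is their union, so that an open-chain aldehyde delivers ring and interflavan bond in one flask. The only ring closed is the six-membered pyran, by exo attack of the tethered arene on the activated carbonyl; C2 and C3 arrive fixed from 19 and should not enolise at −78 °C. The new stereocentre C4 is controlled by C3: in the half-chair of 21 the 2-aryl group is equatorial and the 3-benzyloxy group axial on the α face, so the nucleophile should enter from the β face, trans to O3 (4β, 3,4-trans), as in couplings of 2,3-cis flavan-4-yl cations. The step needs ring closure before any intermolecular event (secured by the six-atom tether to the most nucleophilic carbon and by slow addition of 19 to excess 7) and attack through C8 of the upper unit of 7 rather than a C6 position (the site at which benzylated dimers are known to extend to 4β→8 trimers). Should 7 attack the aldehyde first, the resulting benzylic cation would be closed by the same tethered arene anti to O3, so either order should lead to 22.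

**Step 14**
Reactants: 22 icosa-O-benzyl trimer
Product: 23 epigallocatechin-(4β→8)-epigallocatechin 3-O-gallate-(4β→8)-epigallocatechin (target)
Conditions: H2 (1 atm), Pd(OH)2/C, THF/MeOH/H2O, rt
Reagents that add atoms: none
Why: Hydrogenolysis of all twenty benzyl ethers over Pearlman's catalyst under neutral conditions, to which the gallate ester, the interflavan bonds and all stereocentres should be stable, as in the deprotection of benzylated procyanidin gallates.

**Compound list**
1 | (−)-epigallocatechin, (2R,3R) | O[C@@H]1Cc2c(O)cc(O)cc2O[C@@H]1c1cc(O)c(O)c(O)c1 | starting material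
2 | 5,7,3',4',5'-penta-O-benzyl-(−)-epigallocatechin | O[C@@H]1Cc2c(OCc5ccccc5)cc(OCc5ccccc5)cc2O[C@@H]1c1cc(OCc5ccccc5)c(OCc5ccccc5)c(OCc5ccccc5)c1 | intermediate
3 | 3,5,7,3',4',5'-hexa-O-benzyl-(−)-epigallocatechin | O(Cc5ccccc5)[C@@H]1Cc2c(OCc5ccccc5)cc(OCc5ccccc5)cc2O[C@@H]1c1cc(OCc5ccccc5)c(OCc5ccccc5)c(OCc5ccccc5)c1 | intermediate
4 | 4β-(2-ethoxyethoxy)-5,7,3',4',5'-penta-O-benzyl-epigallocatechin | O[C@@H]1[C@@H](OCCOCC)c2c(OCc5ccccc5)cc(OCc5ccccc5)cc2O[C@@H]1c1cc(OCc5ccccc5)c(OCc5ccccc5)c(OCc5ccccc5)c1 | intermediate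
5 | 3,4,5-tris(benzyloxy)benzoic acid | OC(=O)c1cc(OCc2ccccc2)c(OCc2ccccc2)c(OCc2ccccc2)c1 | starting material
6 | 4β-(2-ethoxyethoxy)-5,7,3',4',5'-penta-O-benzyl-epigallocatechin 3-O-[3,4,5-tris(benzyloxy)benzoate] | O=C(O[C@@H]1[C@@H](OCCOCC)c2c(OCc5ccccc5)cc(OCc5ccccc5)cc2O[C@@H]1c1cc(OCc5ccccc5)c(OCc5ccccc5)c(OCc5ccccc5)c1)c1cc(OCc5ccccc5)c(OCc5ccccc5)c(OCc5ccccc5)c1 | intermediate
7 | [penta-O-benzyl-epigallocatechin 3-O-(tri-O-benzylgallate)]-(4β→8)-hexa-O-benzyl-epigallocatechin, C8 of the upper unit unsubstituted | O=C(O[C@@H]1[C@@H](c2c(OCc5ccccc5)cc(OCc5ccccc5)c3c2O[C@H](c2cc(OCc5ccccc5)c(OCc5ccccc5)c(OCc5ccccc5)c2)[C@H](OCc5ccccc5)C3)c2c(OCc5ccccc5)cc(OCc5ccccc5)cc2O[C@@H]1c1cc(OCc5ccccc5)c(OCc5ccccc5)c(OCc5ccccc5)c1)c1cc(OCc5ccccc5)c(OCc5ccccc5)c(OCc5ccccc5)c1 | intermediate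
8 | (S)-4-benzyloxazolidin-2-one | O=C1N[C@@H](Cc2ccccc2)CO1 | starting material
9 | benzyloxyacetyl chloride | O=C(Cl)COCc1ccccc1 | starting material
10 | (S)-4-benzyl-3-[(benzyloxy)acetyl]oxazolidin-2-one | O=C(COCc1ccccc1)N1[C@@H](Cc2ccccc2)COC1=O | intermediate
11 | 3,4,5-tris(benzyloxy)benzaldehyde | O=Cc1cc(OCc2ccccc2)c(OCc2ccccc2)c(OCc2ccccc2)c1 | starting material
12 | Z dibutylboron enolate of 10 (not isolated) | CCCCB(CCCC)O/C(=C\OCc1ccccc1)N1[C@@H](Cc2ccccc2)COC1=O | intermediate
13 | (S)-4-benzyl-3-[(2S,3R)-2-(benzyloxy)-3-hydroxy-3-[3,4,5-tris(benzyloxy)phenyl]propanoyl]oxazolidin-2-one | O=C([C@@H](OCc1ccccc1)[C@H](O)c1cc(OCc2ccccc2)c(OCc2ccccc2)c(OCc2ccccc2)c1)N1[C@@H](Cc2ccccc2)COC1=O | intermediate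
14 | (1R,2R)-2-(benzyloxy)-1-[3,4,5-tris(benzyloxy)phenyl]propane-1,3-diol | OC[C@@H](OCc1ccccc1)[C@H](O)c1cc(OCc2ccccc2)c(OCc2ccccc2)c(OCc2ccccc2)c1 | intermediate
15 | (1R,2R)-2-(benzyloxy)-3-[(tert-butyldiphenylsilyl)oxy]-1-[3,4,5-tris(benzyloxy)phenyl]propan-1-ol | CC(C)(C)[Si](c1ccccc1)(c1ccccc1)OC[C@@H](OCc1ccccc1)[C@H](O)c1cc(OCc2ccccc2)c(OCc2ccccc2)c(OCc2ccccc2)c1 | intermediate
16 | 1,3-bis(benzyloxy)-5-bromobenzene | Brc1cc(OCc2ccccc2)cc(OCc2ccccc2)c1 | starting material
17 | tert-butyl{(2R,3R)-2-(benzyloxy)-3-[3,5-bis(benzyloxy)phenoxy]-3-[3,4,5-tris(benzyloxy)phenyl]propoxy}diphenylsilane | CC(C)(C)[Si](c1ccccc1)(c1ccccc1)OC[C@@H](OCc1ccccc1)[C@H](Oc1cc(OCc2ccccc2)cc(OCc2ccccc2)c1)c1cc(OCc2ccccc2)c(OCc2ccccc2)c(OCc2ccccc2)c1 | intermediate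
18 | (2R,3R)-2-(benzyloxy)-3-[3,5-bis(benzyloxy)phenoxy]-3-[3,4,5-tris(benzyloxy)phenyl]propan-1-ol | OC[C@@H](OCc1ccccc1)[C@H](Oc1cc(OCc2ccccc2)cc(OCc2ccccc2)c1)c1cc(OCc2ccccc2)c(OCc2ccccc2)c(OCc2ccccc2)c1 | intermediate
19 | (2S,3R)-2-(benzyloxy)-3-[3,5-bis(benzyloxy)phenoxy]-3-[3,4,5-tris(benzyloxy)phenyl]propanal | O=C[C@@H](OCc1ccccc1)[C@H](Oc1cc(OCc2ccccc2)cc(OCc2ccccc2)c1)c1cc(OCc2ccccc2)c(OCc2ccccc2)c(OCc2ccccc2)c1 | intermediate
20 | (2R,3R)-2,3-cis-3,5,7,3',4',5'-hexa-O-benzyl-flavan-3,4-diol, 4-OH free, both C4 epimers (not isolated) | OC1c2c(OCc5ccccc5)cc(OCc5ccccc5)cc2O[C@H](c2cc(OCc5ccccc5)c(OCc5ccccc5)c(OCc5ccccc5)c2)[C@@H]1OCc5ccccc5 | intermediate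
21 | (2R,3R)-2,3-cis-3,5,7,3',4',5'-hexa-O-benzyl-flavan-4-yl cation (not isolated) | [CH+]1c2c(OCc5ccccc5)cc(OCc5ccccc5)cc2O[C@H](c2cc(OCc5ccccc5)c(OCc5ccccc5)c(OCc5ccccc5)c2)[C@@H]1OCc5ccccc5 | intermediate
22 | hexa-O-benzyl-epigallocatechin-(4β→8)-[penta-O-benzyl-epigallocatechin 3-O-(tri-O-benzylgallate)]-(4β→8)-hexa-O-benzyl-epigallocatechin | O=C(O[C@@H]1[C@@H](c2c(OCc5ccccc5)cc(OCc5ccccc5)c3c2O[C@H](c2cc(OCc5ccccc5)c(OCc5ccccc5)c(OCc5ccccc5)c2)[C@H](OCc5ccccc5)C3)c2c(OCc5ccccc5)cc(OCc5ccccc5)c([C@H]3c4c(OCc5ccccc5)cc(OCc5ccccc5)cc4O[C@H](c4cc(OCc5ccccc5)c(OCc5ccccc5)c(OCc5ccccc5)c4)[C@@H]3OCc5ccccc5)c2O[C@@H]1c1cc(OCc5ccccc5)c(OCc5ccccc5)c(OCc5ccccc5)c1)c1cc(OCc5ccccc5)c(OCc5ccccc5)c(OCc5ccccc5)c1 | intermediate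
23 | epigallocatechin-(4β→8)-epigallocatechin 3-O-gallate-(4β→8)-epigallocatechin | O=C(O[C@@H]1[C@@H](c2c(O)cc(O)c3c2O[C@H](c2cc(O)c(O)c(O)c2)[C@H](O)C3)c2c(O)cc(O)c([C@H]3c4c(O)cc(O)cc4O[C@H](c4cc(O)c(O)c(O)c4)[C@@H]3O)c2O[C@@H]1c1cc(O)c(O)c(O)c1)c1cc(O)c(O)c(O)c1 | target

**Step count and risks**
Total step count: 14. Longest linear sequence: 9 steps (steps 6 to 14).

Steps most likely to fail:

1. Step 13 (labelled step). What may go wrong: chain growth of the newly formed top unit through its own ring-A carbons before capture by the dimer, attack through a C6 position instead of C8, loss of H3 from the C4 cation to a flav-3-ene, or acid-induced scrambling of the existing interflavan bond. Fallback with known chemistry: setting out from 4, benzylation of the 3-OH (NaH, BnBr, DMF) would give 3-O-benzyl-4β-(2-ethoxyethoxy)-5,7,3',4',5'-penta-O-benzyl-epigallocatechin F1. Its established TMSOTf-mediated coupling with excess 7 in CH2Cl2 at −78 °C should return to the route at 22. In this variant the top pyran ring comes from the chiral pool and is not closed in the route.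

2. Step 10. What may go wrong: β-hydride elimination from the palladium alkoxide (oxidation of the benzylic alcohol with reduction of the aryl bromide) and slow coupling at the hindered carbinol. Fallback: setting out from 15, Dess–Martin oxidation would give (R)-2-(benzyloxy)-3-[(tert-butyldiphenylsilyl)oxy]-1-[3,4,5-tris(benzyloxy)phenyl]propan-1-one F2. Chelation-controlled reduction with Zn(BH4)2 in Et2O at low temperature should give the anti alcohol (1S,2R)-2-(benzyloxy)-3-[(tert-butyldiphenylsilyl)oxy]-1-[3,4,5-tris(benzyloxy)phenyl]propan-1-ol F3. A Mitsunobu reaction of this alcohol with commercial 3,5-bis(benzyloxy)phenol (PPh3, DIAD, toluene, 0 °C) should form the aryl ether with inversion and come back to the route at 17.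

3. Step 5. What may go wrong: chain growth through the unblocked C8 of the electrophile and competing attack through C6 of 3. Fallback (bromine capping): setting out from 4, NBS in CH2Cl2 at −78 → 0 °C would give 8-bromo-4β-(2-ethoxyethoxy)-5,7,3',4',5'-penta-O-benzyl-epigallocatechin F4, whose ring A is deactivated as a nucleophile. Near-equimolar TMSOTf coupling with 3 should give [8-bromo-penta-O-benzyl-epigallocatechin]-(4β→8)-hexa-O-benzyl-epigallocatechin F5 with a free 3-OH. Bromine–lithium exchange (n-BuLi, 2.5 equiv, THF, −78 °C) and protonation with MeOH would give the debrominated dimer alcohol [penta-O-benzyl-epigallocatechin]-(4β→8)-hexa-O-benzyl-epigallocatechin F6. Steglich esterification of F6 with 5 should come back to the route at 7.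

**Further compounds**
F1 | step 13 | 3-O-benzyl-4β-(2-ethoxyethoxy)-5,7,3',4',5'-penta-O-benzyl-epigallocatechin | O(Cc5ccccc5)[C@@H]1[C@@H](OCCOCC)c2c(OCc5ccccc5)cc(OCc5ccccc5)cc2O[C@@H]1c1cc(OCc5ccccc5)c(OCc5ccccc5)c(OCc5ccccc5)c1
F2 | step 10 | (R)-2-(benzyloxy)-3-[(tert-butyldiphenylsilyl)oxy]-1-[3,4,5-tris(benzyloxy)phenyl]propan-1-one | CC(C)(C)[Si](c1ccccc1)(c1ccccc1)OC[C@@H](OCc1ccccc1)C(=O)c1cc(OCc2ccccc2)c(OCc2ccccc2)c(OCc2ccccc2)c1
F3 | step 10 | (1S,2R)-2-(benzyloxy)-3-[(tert-butyldiphenylsilyl)oxy]-1-[3,4,5-tris(benzyloxy)phenyl]propan-1-ol | CC(C)(C)[Si](c1ccccc1)(c1ccccc1)OC[C@@H](OCc1ccccc1)[C@@H](O)c1cc(OCc2ccccc2)c(OCc2ccccc2)c(OCc2ccccc2)c1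
F4 | step 5 | 8-bromo-4β-(2-ethoxyethoxy)-5,7,3',4',5'-penta-O-benzyl-epigallocatechin | O[C@@H]1[C@@H](OCCOCC)c2c(OCc5ccccc5)cc(OCc5ccccc5)c(Br)c2O[C@@H]1c1cc(OCc5ccccc5)c(OCc5ccccc5)c(OCc5ccccc5)c1
F5 | step 5 | [8-bromo-5,7,3',4',5'-penta-O-benzyl-epigallocatechin]-(4β→8)-3,5,7,3',4',5'-hexa-O-benzyl-epigallocatechin | O[C@@H]1[C@@H](c2c(OCc5ccccc5)cc(OCc5ccccc5)c3c2O[C@H](c2cc(OCc5ccccc5)c(OCc5ccccc5)c(OCc5ccccc5)c2)[C@H](OCc5ccccc5)C3)c2c(OCc5ccccc5)cc(OCc5ccccc5)c(Br)c2O[C@@H]1c1cc(OCc5ccccc5)c(OCc5ccccc5)c(OCc5ccccc5)c1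
F6 | step 5 | [5,7,3',4',5'-penta-O-benzyl-epigallocatechin]-(4β→8)-3,5,7,3',4',5'-hexa-O-benzyl-epigallocatechin | O[C@@H]1[C@@H](c2c(OCc5ccccc5)cc(OCc5ccccc5)c3c2O[C@H](c2cc(OCc5ccccc5)c(OCc5ccccc5)c(OCc5ccccc5)c2)[C@H](OCc5ccccc5)C3)c2c(OCc5ccccc5)cc(OCc5ccccc5)cc2O[C@@H]1c1cc(OCc5ccccc5)c(OCc5ccccc5)c(OCc5ccccc5)c1
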